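## Retrosynthetic overview

- Ring B (the dihydropyran made of the hemiketal carbon, its ring oxygen, pyranone C-4 and C-3, and the two ring-fusion methines) is a warfarin-type hemiketal of a 1,5-dicarbonyl: the ring-A ketone sits five atoms from the pyranone C-4 oxygen. This is the de Mayo retron, so ring B is traced back to a cyclobutanol (hemiketal carbon, pyranone C-3, the two methines) that opens by retro-aldol and re-closes through oxygen (4 → 6).
- The cyclobutanol comes from an intramolecular [2+2] photocycloaddition of the enolised acyl group of a 3-acyl-4-hydroxy-6-methyl-2-pyranone onto the cis-alkene of a 6,8-dioxabicyclo[3.2.1]oct-3-ene (rings C and D), tethered through the ketal carbon. This also closes ring A (the cyclohexane) and sets both methines from the exo face.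
- Acylpyranone: C-acylation of 4-hydroxy-6-methyl-2-pyranone (ring E, bought) with a bicyclic ketal acid. Bicyclic ketal: Z-enone/acetonide exchange. Ynone: lithium acetylide plus (R)-5-oxotetrahydrofuran-2-carboxylic acid (source of the secondary carbinol centre).
- Alkyne: two successive tosylate displacements on L-threitol acetonide ditosylate (source of the two diol centres).
- Ring order: E (bought) → C and D together → A with the cyclobutane → B by ring expansion.

Key step: step 7

Assumption: the hemiketal carbon of ring B is configurationally labile (ring–chain tautomerism) and is taken to settle in the anomerically stabilised configuration of the natural product; ring–chain tautomeric compounds 7 and 16 are drawn open-chain.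

## Route

Step 1
Reactants: 1 L-threitol acetonide 1,4-ditosylate
Product: 2 [(4S,5S)-5-hexyl-2,2-dimethyl-1,3-dioxolan-4-yl]methyl 4-methylbenzenesulfonate
Conditions: n-C5H11MgBr (0.5 equiv, 1 in twofold excess), Li2CuCl4 (cat.), THF, −30 → 0 °C
Reagents that add atoms: pentylmagnesium bromide, CCCCC[Mg]Br
Why: Copper-catalysed Grignard–tosylate cross-coupling (SN2 at a primary carbon) should give mainly mono-substitution when 1 is in excess (surplus 1 is recovered); no stereocentre is touched.

Step 2
Reactants: 2 monotosylate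
Product: 3 (4S,5S)-4-hexyl-2,2-dimethyl-5-(prop-2-yn-1-yl)-1,3-dioxolane
Conditions: LiC≡CH·H2NCH2CH2NH2, DMSO, 10 °C → rt
Reagents that add atoms: lithium acetylide–ethylenediamine complex, [Li+].[C-]#C.NCCN
Why: SN2 alkylation of lithium acetylide by a primary tosylate in DMSO, a standard route to propargyl dioxolanes; both stereocentres are spectators.

Step 3
Reactants: 3 alkyne; 4 (2R)-5-oxotetrahydrofuran-2-carboxylic acid
Product: 7 (2R)-8-[(4S,5S)-5-hexyl-2,2-dimethyl-1,3-dioxolan-4-yl]-2-hydroxy-5-oxooct-6-ynoic acid, via lithium acetylide 5 (not isolated), via lithium carboxylate 6 (not isolated)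
Conditions: 3, n-BuLi, THF, −78 °C; 4, LiN(SiMe3)2 (1.0 equiv), THF, −78 °C; combine, −78 → −40 °C; aq. HCl to pH 3
Reagents that add atoms: none
Why: Acetylide addition to a γ-lactone, arrested at the lactolate at low temperature, should give the γ-hydroxy ynone; the carboxylate is inert to the acetylide and the R centre of 4 is not enolised, so it is carried over unchanged.

Step 4
Reactants: 7 hydroxy ynone acid
Product: 9 (2R)-2-[(tert-butyldimethylsilyl)oxy]-8-[(4S,5S)-5-hexyl-2,2-dimethyl-1,3-dioxolan-4-yl]-5-oxooct-6-ynoic acid, via bis-silyl compound 8 (not isolated)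
Conditions: TBSOTf (2.5 equiv), 2,6-lutidine, CH2Cl2, −78 → 0 °C; then aq. citric acid, THF, rt
Reagents that add atoms: tert-butyldimethylsilyl trifluoromethanesulfonate, CC(C)(C)[Si](C)(C)OS(=O)(=O)C(F)(F)F
Why: Silylation of the open-chain secondary alcohol (the silyl ester formed alongside is cleaved on aqueous work-up) with a non-nucleophilic base avoids conjugate addition to the ynone; the protection keeps this hydroxyl out of the later ketalisation.

Step 5
Reactants: 9 silyloxy ynone acid
Product: 11 (2R)-2-[(tert-butyldimethylsilyl)oxy]-4-[(1S,5R,7S)-7-hexyl-6,8-dioxabicyclo[3.2.1]oct-3-en-5-yl]butanoic acid, via Z-enone 10 (not isolated)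
Conditions: H2 (1 atm), Pd/CaCO3 poisoned with Pb(OAc)2, quinoline, EtOAc, rt; filter; then PPTS, MeCN–H2O, 40 °C
Reagents that add atoms: none
Why: Lindlar-type cis-semihydrogenation gives the Z-enone, and acid then exchanges the acetonide for the intramolecular ketal (thermodynamically controlled bicycloketalisation, possible only for the Z-alkene); the ketal carbon configuration is dictated by the two S diol carbons and the threo diol places hexyl exo.

Step 6
Reactants: 11 bicyclic ketal acid; 12 4-hydroxy-6-methyl-2H-pyran-2-one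
Product: 14 3-{(2R)-2-[(tert-butyldimethylsilyl)oxy]-4-[(1S,5R,7S)-7-hexyl-6,8-dioxabicyclo[3.2.1]oct-3-en-5-yl]butanoyl}-4-hydroxy-6-methyl-2H-pyran-2-one, via enol ester 13 (not isolated)
Conditions: DCC, DMAP, CH2Cl2, rt → 40 °C
Reagents that add atoms: none
Why: Steglich-type O-acylation of the pyranone followed by DMAP-mediated O→C acyl migration to C-3 (Fries-type) is the standard entry to 3-acyl-4-hydroxy-2-pyranones; the neutral conditions spare the vinyl ketal and the silyl ether.

Step 7
Reactants: 14 acylpyranone
Product: 17 O-TBS-trichopsistide B (silyl ether of the secondary hydroxyl), via cyclobutanol 15 (not isolated), via ring-opened ketone 16 (not isolated)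
Conditions: hν (350 nm, Pyrex), degassed MeCN (5 mM), rt; the photoadduct fragments on standing
Reagents that add atoms: none
Why: Excitation of the hydrogen-bonded exocyclic enol of the 3-acyl-4-hydroxypyranone (the de Mayo chromophore) should give intramolecular [2+2] photocycloaddition with the tethered cis-alkene to spiro-cyclobutanol 15, whose four-membered ring (carbinol carbon, pyranone C-3, the two former alkene carbons) is a strained β-hydroxy dione that undergoes retro-aldol cleavage of the carbinol–C-3 bond to ketone 16; the pyranone 4-OH then adds to that ketone as in warfarin-type ring–chain tautomerism, so the cyclobutane becomes the six-membered dihydropyran hemiketal by a two-atom ring expansion (net 1,3-shift of the carbinol carbon from C-3 to O-4, driven by release of cyclobutane strain). The closest known reaction type is the intramolecular de Mayo reaction of enolised β-diketones bearing alkenyl tethers, here with the 1,5-diketone captured as a cyclic hemiketal. Ring A closes in the photocycloaddition by 6-exo attack of the enol (acyl) carbon on the proximal alkene carbon followed by four-membered closure at pyranone C-3 (the straight adduct), and ring B closes by 6-exo-trig addition of the enol oxygen to the ketone. The two methine stereocentres are set by suprafacial addition to the exo face of the 6,8-dioxabicyclo[3.2.1]octene, anti to the O–CH(hexyl) bridge, which puts the ring-A bond axial and the pyranone equatorial on ring C with both hydrogens endo (cis); the hemiketal carbon equilibrates to the axial, anomerically stabilised hydroxyl trans-fused to ring A, and the carbinol and spiro centres of 15 are destroyed again. The step needs straight rather than crossed regiochemistry and reaction at the exocyclic enol rather than at the pyranone ring double bonds: the four-atom tether through the quaternary ketal carbon allows only the six-membered closure, the two-atom bridge blocks the endo face, and the product no longer absorbs at the irradiation wavelength.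

Step 8
Reactants: 17 O-TBS-trichopsistide B
Product: 18 Trichopsistide B
Conditions: HF·pyridine, pyridine, THF, 0 °C → rt
Reagents that add atoms: none
Why: Fluoride-mediated desilylation under mildly acidic, buffered conditions should free the secondary hydroxyl without opening the hemiketal or ketal and without epimerising the α-hydroxy ketone latent in ring B.

## Compound list

1 | [(4S,5S)-2,2-dimethyl-1,3-dioxolane-4,5-diyl]dimethanol bis(4-methylbenzenesulfonate) (L-threitol acetonide 1,4-ditosylate) | CC1(C)O[C@@H](COS(=O)(=O)c2ccc(C)cc2)[C@H](COS(=O)(=O)c2ccc(C)cc2)O1 | starting material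
2 | [(4S,5S)-5-hexyl-2,2-dimethyl-1,3-dioxolan-4-yl]methyl 4-methylbenzenesulfonate | CC1(C)O[C@@H](CCCCCC)[C@H](COS(=O)(=O)c2ccc(C)cc2)O1 | intermediate
3 | (4S,5S)-4-hexyl-2,2-dimethyl-5-(prop-2-yn-1-yl)-1,3-dioxolane | CC1(C)O[C@@H](CCCCCC)[C@H](CC#C)O1 | intermediate
4 | (2R)-5-oxotetrahydrofuran-2-carboxylic acid | O=C(O)[C@H]1CCC(=O)O1 | starting material
5 | lithium acetylide of 3 | CC1(C)O[C@@H](CCCCCC)[C@H](CC#C[Li])O1 | intermediate (not isolated)
6 | lithium (2R)-5-oxotetrahydrofuran-2-carboxylate | [Li+].[O-]C(=O)[C@H]1CCC(=O)O1 | intermediate (not isolated)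
7 | (2R)-8-[(4S,5S)-5-hexyl-2,2-dimethyl-1,3-dioxolan-4-yl]-2-hydroxy-5-oxooct-6-ynoic acid (open form of its lactol) | CC1(C)O[C@@H](CCCCCC)[C@H](CC#CC(=O)CC[C@@H](O)C(=O)O)O1 | intermediate
8 | tert-butyldimethylsilyl ester of 9 (bis-silyl compound) | CC1(C)O[C@@H](CCCCCC)[C@H](CC#CC(=O)CC[C@@H](O[Si](C)(C)C(C)(C)C)C(=O)O[Si](C)(C)C(C)(C)C)O1 | intermediate (not isolated)
9 | (2R)-2-[(tert-butyldimethylsilyl)oxy]-8-[(4S,5S)-5-hexyl-2,2-dimethyl-1,3-dioxolan-4-yl]-5-oxooct-6-ynoic acid | CC1(C)O[C@@H](CCCCCC)[C@H](CC#CC(=O)CC[C@@H](O[Si](C)(C)C(C)(C)C)C(=O)O)O1 | intermediate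
10 | (2R,6Z)-2-[(tert-butyldimethylsilyl)oxy]-8-[(4S,5S)-5-hexyl-2,2-dimethyl-1,3-dioxolan-4-yl]-5-oxooct-6-enoic acid | CC1(C)O[C@@H](CCCCCC)[C@H](C/C=C\C(=O)CC[C@@H](O[Si](C)(C)C(C)(C)C)C(=O)O)O1 | intermediate (not isolated)
11 | (2R)-2-[(tert-butyldimethylsilyl)oxy]-4-[(1S,5R,7S)-7-hexyl-6,8-dioxabicyclo[3.2.1]oct-3-en-5-yl]butanoic acid | CCCCCC[C@@H]1O[C@@]2(CC[C@@H](O[Si](C)(C)C(C)(C)C)C(=O)O)C=CC[C@@H]1O2 | intermediate
12 | 4-hydroxy-6-methyl-2H-pyran-2-one | Cc1cc(O)cc(=O)o1 | starting material
13 | 6-methyl-2-oxo-2H-pyran-4-yl ester of 11 (enol ester) | CCCCCC[C@@H]1O[C@@]2(CC[C@@H](O[Si](C)(C)C(C)(C)C)C(=O)Oc3cc(C)oc(=O)c3)C=CC[C@@H]1O2 | intermediate (not isolated)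
14 | 3-{(2R)-2-[(tert-butyldimethylsilyl)oxy]-4-[(1S,5R,7S)-7-hexyl-6,8-dioxabicyclo[3.2.1]oct-3-en-5-yl]butanoyl}-4-hydroxy-6-methyl-2H-pyran-2-one | CCCCCC[C@@H]1O[C@@]2(CC[C@@H](O[Si](C)(C)C(C)(C)C)C(=O)c3c(O)cc(C)oc3=O)C=CC[C@@H]1O2 | intermediate
15 | spiro-cyclobutanol photoadduct: the former acyl carbon (tertiary carbinol) and pyranone C-3 (spiro carbon of a 6-methyl-2H-pyran-2,4(3H)-dione, either configuration) are bonded to the two former alkene carbons on the exo face of the bicyclic ketal; the cyclobutane is cis-fused to rings A and C, with OH and both cyclobutane H on one face | CCCCCC[C@@H]1O[C@]23CC[C@@H](O[Si](C)(C)C(C)(C)C)[C@]4(O)C5(C(=O)C=C(C)OC5=O)[C@H](C[C@@H]1O2)[C@H]34 | intermediate (not isolated)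
16 | ring-opened ketone: 4-hydroxy-6-methyl-2-pyranone bonded through C-3 (equatorial, exo) to C-3 of the 7-hexyl-6,8-dioxabicyclo[3.2.1]octane, whose C-4–C-5 bond carries the cis-fused (R)-silyloxy cyclohexanone (C=O on C-4, axial) | CCCCCC[C@@H]1O[C@]23CC[C@@H](O[Si](C)(C)C(C)(C)C)C(=O)[C@@H]3[C@@H](C[C@@H]1O2)c5c(O)cc(C)oc5=O | intermediate (not isolated)
17 | O-TBS-trichopsistide B (tert-butyldimethylsilyl ether of the secondary hydroxyl next to the hemiketal carbon) | CCCCCC[C@@H]1O[C@]23CC[C@@H](O[Si](C)(C)C(C)(C)C)[C@@]4(O)Oc5cc(C)oc(=O)c5[C@H](C[C@@H]1O2)[C@H]34 | intermediate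
18 | Trichopsistide B | CCCCCC[C@@H]1O[C@]23CC[C@@H](O)[C@@]4(O)Oc5cc(C)oc(=O)c5[C@H](C[C@@H]1O2)[C@H]34 | target

## Step count and risks

Total step count: 8. Longest linear sequence: 8 steps (1 → 2 → 3 → 7 → 9 → 11 → 14 → 17 → 18); 4 and 12 enter as bought building blocks.

The three steps most likely to fail:

**Step 7.** The excited hydrogen-bonded enol may decay unproductively by proton transfer, the biradical may close in the crossed sense or revert, or the 2-pyranone may undergo secondary photoreaction. The fallback sets out from 14 and returns at 15. The enol proton is replaced by a BF2 bridge, a chromophore known for de Mayo-type [2+2] additions. Treating 14 with BF3·OEt2 and i-Pr2NEt (CH2Cl2, 0 °C) should give the difluoroboron chelate of 14 F1. Irradiation at 390–405 nm, where the pyranone product is transparent, should give the cyclobutane-fused difluorodioxaborinane F2. NaOAc in aqueous MeOH removes the boron bridge and delivers cyclobutanol 15, which fragments and closes to 17 as in step 7.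

**Step 3.** The lactolate may collapse early and take up a second acetylide, or the addition may stall because the lithium carboxylate of the lactone dissolves poorly. The fallback sets out from 4 and returns at 9. Lactone 4 is opened with MeNH(OMe)·HCl and i-PrMgCl (THF, −20 °C) to the hydroxy Weinreb amide acid F3. Silylation with TBSOTf and 2,6-lutidine gives the bis-silyl Weinreb amide F4, whose silyl ester is cleaved on aqueous work-up to the silyloxy Weinreb amide acid F5. F5 is added at −78 °C to two equivalents of lithium acetylide 5 (the first forms the carboxylate); the chelated adduct cannot take up a second acetylide and should give ynone acid 9 on acidic work-up, bypassing 7 and 8.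

**Step 5.** The Z-enone may isomerise to the E-enone or suffer conjugate addition of the freed hydroxyls before the ketal closes, the alkyne may be over-reduced, or the silyl ether may be lost under the acid. The fallback sets out from 3 and 4 (as its salt 6) and returns at 11. It makes the ring alkene by ring-closing metathesis, so no Z-enone occurs.
- Alkyne 3 is semi-hydrogenated (H2, Pd/CaCO3 poisoned with Pb(OAc)2, quinoline) to the allyl dioxolane F6.
- Salt 6 is opened with CH2=CHMgBr (THF, −78 °C) to the hydroxy vinyl ketone acid F7. Silylation (TBSOTf, 2,6-lutidine) gives the bis-silyl vinyl ketone F8, which is cleaved on work-up to the silyloxy vinyl ketone acid F9.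
- Acetonide-to-ketal exchange between F6 and F9 (TMSOTf cat., CH2Cl2, −40 °C, acetone removed) should give the vinyl ketal F10 as both epimers at the ketal carbon.
- RuCl2(H2IMes)(=CH-2-(i-PrO)C6H4) (second-generation Hoveyda–Grubbs catalyst) in CH2Cl2 should close the epimer with vinyl cis to allyl to 11; the other epimer is re-equilibrated with acid and recycled.

## Further compounds

F1 | step 7 | difluoroboron chelate of 14 (O–BF2–O bridge between the acyl oxygen and the pyranone 4-oxygen) | CCCCCC[C@@H]1O[C@@]2(CC[C@@H](O[Si](C)(C)C(C)(C)C)C3=C4C(=O)OC(C)=CC4=[O+][B-](F)(F)O3)C=CC[C@@H]1O2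
F2 | step 7 | cyclobutane-fused difluorodioxaborinane (BF2-bridged form of cyclobutanol 15) | CCCCCC[C@@H]1O[C@]23CC[C@@H](O[Si](C)(C)C(C)(C)C)[C@]4(O5)[C@]6(C(=O)OC(C)=CC6=[O+][B-]5(F)F)[C@H](C[C@@H]1O2)[C@H]34
F3 | step 3 | (2R)-2-hydroxy-5-[methoxy(methyl)amino]-5-oxopentanoic acid | CON(C)C(=O)CC[C@@H](O)C(=O)O
F4 | step 3 | tert-butyldimethylsilyl (2R)-2-[(tert-butyldimethylsilyl)oxy]-5-[methoxy(methyl)amino]-5-oxopentanoate | CON(C)C(=O)CC[C@@H](O[Si](C)(C)C(C)(C)C)C(=O)O[Si](C)(C)C(C)(C)C
F5 | step 3 | (2R)-2-[(tert-butyldimethylsilyl)oxy]-5-[methoxy(methyl)amino]-5-oxopentanoic acid | CON(C)C(=O)CC[C@@H](O[Si](C)(C)C(C)(C)C)C(=O)O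
F6 | step 5 | (4S,5S)-4-hexyl-2,2-dimethyl-5-(prop-2-en-1-yl)-1,3-dioxolane | CC1(C)O[C@@H](CCCCCC)[C@H](CC=C)O1
F7 | step 5 | (2R)-2-hydroxy-5-oxohept-6-enoic acid | C=CC(=O)CC[C@@H](O)C(=O)O
F8 | step 5 | tert-butyldimethylsilyl (2R)-2-[(tert-butyldimethylsilyl)oxy]-5-oxohept-6-enoate | C=CC(=O)CC[C@@H](O[Si](C)(C)C(C)(C)C)C(=O)O[Si](C)(C)C(C)(C)C
F9 | step 5 | (2R)-2-[(tert-butyldimethylsilyl)oxy]-5-oxohept-6-enoic acid | C=CC(=O)CC[C@@H](O[Si](C)(C)C(C)(C)C)C(=O)O
F10 | step 5 | (2R)-2-[(tert-butyldimethylsilyl)oxy]-4-[(4S,5S)-2-ethenyl-5-hexyl-4-(prop-2-en-1-yl)-1,3-dioxolan-2-yl]butanoic acid (both epimers at the ketal carbon) | C=CC1(CC[C@@H](O[Si](C)(C)C(C)(C)C)C(=O)O)O[C@@H](CCCCCC)[C@H](CC=C)O1
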